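The rate constants are invented; the run is a simulation.

With 1 mol% of free catalyst on 0.65 M of substrate and 2.00 equiv of partner, the flask holds 0.00650 M of free catalyst, and that small amount is what we watch.

    substrate + partner + free catalyst ⇌ target + free catalyst, rate k1*[substrate]*[partner]*[free catalyst] forward; the back reaction follows from the equilibrium constant (K1 = 1.2 M⁻¹, k1 = 14 M⁻² h⁻¹, Ea1 = 55.0 kJ mol⁻¹, ΔH1 = −30.0 kJ mol⁻¹)
    free catalyst → spent catalyst A (k2 = 0.13 h⁻¹, Ea2 = 108 kJ mol⁻¹)
    substrate + free catalyst → spent catalyst B (k3 = 0.35 M⁻¹ h⁻¹, Ea3 = 82.0 kJ mol⁻¹)
    target ⇌ isomer of the product (K4 = 0.64, k4 = 0.0065 h⁻¹, Ea4 = 109 kJ mol⁻¹, ΔH4 = −9.00 kJ mol⁻¹)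
    (constants at 50 °C)

| setting | Friday's | Saturday's | Thursday's | Monday's |
|---|---|---|---|---|
| substrate | 0.65 M | 0.65 M | 0.65 M | 0.65 M |
| partner | 2.00 equiv | 2.00 equiv | 2.00 equiv | 2.00 equiv |
| free catalyst | 1 mol% | 1 mol% | 1 mol% | 1 mol% |
| temperature | 20 °C | 50 °C | 110 °C | 80 °C |
| time | 10 h | 10 h | 10 h | 10 h |

- the list of constants is for 50 °C, to be carried to other temperatures by the activation energies and enthalpies

- the flask that comes out highest in amount of target, in percent of the substrate charged, or "all alike" when all lie within 1.5 percentage points (Friday's / Saturday's / Thursday's / Monday's / all alike)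
- target at the end, in percent of the substrate charged, Friday's
- target at the end, in percent of the substrate charged, Saturday's
- target at the end, in percent of the substrate charged, Thursday's
- target at the end, in percent of the substrate charged, Monday's

You asked for a quick number, with the hunch that the hottest flask gives most target; we reckon it otherwise, in these steps.

1. The concentration that sets the order of the rate is the free catalyst, c: the forward rate is first order in it, and it dies. Holding substrate at its charge makes that loss pseudo-first-order, with constant λ = k2 + k3·[substrate] = 0.357 h⁻¹ in Saturday's flask. Its mean life, 2.80 h, is shorter than the run.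

2. So we carry the catalyst budget N, the fraction of substrate that the catalyst's working life turns over at the starting rate: N = k1·[partner]·c/λ = 0.331 for Saturday's flask.

3. The reversible step sets a ceiling X, the converted fraction at its equilibrium. With g = K1·[substrate] = 0.780, the balance g(1−X)(e−X) = X, where e is the equivalents of partner, gives X = 53.4 %.

4. Conversion bends towards that ceiling, so we take x = X(1 − exp(−N/X)) = 24.7 % for Saturday's flask. That x counts target plus isomer, for in the scheme isomer forms from target and from nothing else, at whatever speed that step runs. The isomerisation's relaxation half-life of 41.6 h in Saturday's flask is longer than the run, so we expect target to hold the larger part of x there.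

5. Heating works against the budget: the loss to spent catalyst A has 53.0 kJ mol⁻¹ more activation energy than the forward step, and the loss to spent catalyst B has 27.0 kJ mol⁻¹ more. From coldest to hottest flask the first loss speeds up 33000-fold and the forward step 200-fold, while K1 falls to 0.209 M⁻¹ in Thursday's flask. Friday's flask we have not reckoned by this budget, so placing Saturday's above it is our judgement.

The forecast, opening with “Catalyst death limits everything”, named Saturday's and gave 12.2 % for Friday's, 23.8 % for Saturday's, 2 % for Thursday's and 5.7 % for Monday's.

The simulation gives Saturday's as highest, with 12.3 % for Friday's, 23.7 % for Saturday's, 2.02 % for Thursday's and 5.72 % for Monday's.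

Saturday's flask ended with 23.7 % of target and 1.16 % of isomer, together 24.9 % against our x of 24.7 %. Its neighbour charged with 4 mol% of free catalyst keeps the same λ and X, but its budget is 1.32, now larger than X, so the same formula gives 48.9 %. That flask ended with 47.0 % of target and 2.55 % of isomer, together 49.5 %.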